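(The numbers in the tables are simulated for an exercise, noise included.)

| setting | summer | flask |
|---|---|---|
| substrate | 1.4 M | 0.70 M |
| gas phase | 200 mM (held) | 200 mM (held) |
| catalyst | 110 mM | 110 mM |
| added ligand | 71 mM | 71 mM |
| remark | run made earlier |  |
| time |  | 80 min |

summer run (percent of the substrate charged): time / min: target / % = 1.33: 0; 4.00: 2.0; 6.00: 1.9; 10.0: 3.2; 15.0: 4.1; 20.0: 7.1; 25.0: 9.6

(standard deviation of a reading: 1 percentage point)

- what was read earlier has a scatter of 1 percentage point, one standard deviation
- at the start none of the gas phase is in solution

- target at 80 min, in percent of the substrate charged
- the change that raises the amount of target at 80 min, in percent of the substrate charged most ("none" if none brings more than 2 percentage points) (delta / theta / zeta / none)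
- amount of target at 80 min, in percent of the substrate charged, after delta

- delta: doubling the saturation concentration of gas phase, all else as stated
- theta: doubling the amount of catalyst, all else as stated
- zeta: doubling the transfer coefficient of the gas phase, all else as stated

1. Gas that has crossed the surface, less gas still dissolved, equals substrate gone, taking one gas per substrate. A full solution holds 200 mM, less than the 0.70 M of substrate, so dissolved gas is the limiting reagent of the liquid and has to be refilled. For this flask L = 3.50, the gas load, charged substrate over saturation concentration: the count of full solutions that must cross.

2. In the summer run, target rose at a read pace of 7.70 mM/min late on, with the scatter of two readings in it. My own reckoning holds that pace for 80 min: the flask would draw 3.08 of its L, or 88.0% of its substrate. This is a rough estimate from two scattered readings of target, neither a bound on substrate gone nor a forecast of target.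

3. Delta, by hand: L falls to 1.75, and the gap that drives refilling widens.

4. Zeta, by hand: L stays, and the same gap refills faster.

5. Theta, by hand: L stays, and dissolved gas is used faster, which widens the gap somewhat.

6. The forecast gives 42% (25% to 70%) and picks delta, with 62% (38% to 90%), because “raising the saturation concentration increases both the driving force and the dissolved gas”.

7. The flask gives 36.8% of target beside 35.9% of isomer of the product, with 27% of substrate left. Delta gives 46.4%; the gains are 9.6 percentage points for delta, 7.4 points for zeta and 6.9 points for theta.

    gas phase ⇌ dissolved gas, rate k1*(csat - [dissolved gas]) (kL = 0.0519 /min)
    substrate + dissolved gas + catalyst → catalyst + target (k = 4.45 /M²/min)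
    target ⇌ isomer of the product (K = 1.20, k = 0.0610 /min)
    catalyst + added ligand ⇌ idle complex, settled at all times (K = 27.2 /M)

8. Of its L, this flask has drawn 2.55 for the substrate gone by 80 min. At 36.2 min, dissolved gas has a half-life of 5.3 min by reaction, shorter than the 13.4 min half-life of refilling, and at 40.0 min c(dissolved gas) reads 0.0558 M. At 80.0 min the two half-lives match, 13 min by reaction, and c(dissolved gas) reads 0.0875 M. The neighbour flask with 1.8 M of substrate has L = 9.00, draws 3.56 of it, and ends at 0.0279 M of dissolved gas.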